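**Plan**
1. Retrosynthesis: the C4'' carbonyl is taken back to CH2 (flavan). Ring C'' is then cut at C3''–C4'' and O1''–C2'' into an ortho-quinone methide on ring A'' and 4-vinylphenol. The C3–C6'' biaryl bond is cut next (Suzuki–Miyaura), and the flavone pyranone last (1,3-diketone cyclodehydration).
2. Enabling feature: O1'' (on C8a'') and C4'' (on C4a'') are ortho neighbours on the phloroglucinol ring A'', so ring C'' is a latent ortho-quinone methide adduct. C2'' carries a 4-hydroxyphenyl group whose para-hydroxyl can take up positive charge at C2'' and hydrogen-bond to a chiral acid.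
3. Forward order: flavone rings A and C, iodide at C3, biaryl bond to ring A'' (O5''/O7'' benzylated, O1'' silylated), release of O1'', ortho-formylation and reduction, closure of ring C'' with 4-vinylphenol, C4'' oxidation, hydrogenolysis.
4. Stereochemistry: C2'' (R) is the only stereocentre. It is set in the ring C'' closure by a chiral phosphoric acid and is not touched afterwards.

Key step: step 11

Assumption: the C3–C6'' biaryl axis is not defined in the target and is not controlled; rotamers about it are carried together.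
Assumption: the sense of induction of the acid cannot be predicted with certainty; the (R)-acid is written and its antipode would be used if the (2S)-flavan is favoured.
Remark: 4-vinylphenol is freed from its commercial glycol solution by extraction and used at once, since it polymerises on standing.

**Route**

Step 1
Reactants: 1 1-(2,6-dihydroxy-4-methoxyphenyl)ethanone; 2 4-methoxybenzoyl chloride
Product: 3 1-(2,6-dihydroxy-4-methoxyphenyl)-3-(4-methoxyphenyl)propane-1,3-dione
Conditions: LiN(SiMe3)2 (4.2 equiv), THF, −78 to −10 °C; then 2, −78 °C to rt; aq. HCl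
Reagents that add atoms: none
Why: Excess amide base deprotonates both phenols and the methyl ketone of 1, and the enolate carbon is acylated by the acid chloride (Claisen-type C-acylation, the direct variant of the Baker–Venkataraman route), so the 1,3-diketone should form without phenol protection.

Step 2
Reactants: 3 1-(2,6-dihydroxy-4-methoxyphenyl)-3-(4-methoxyphenyl)propane-1,3-dione
Product: 4 5-hydroxy-7-methoxy-2-(4-methoxyphenyl)-4H-chromen-4-one
Conditions: H2SO4 (cat.), AcOH, 95 °C
Reagents that add atoms: none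
Why: Acid-catalysed cyclodehydration of an ortho-hydroxyaryl 1,3-diketone closes the pyranone ring, and either of the two equivalent phenols of 3 gives the same flavone.

Step 3
Reactants: 4 5-hydroxy-7-methoxy-2-(4-methoxyphenyl)-4H-chromen-4-one
Product: 5 5-(benzyloxy)-7-methoxy-2-(4-methoxyphenyl)-4H-chromen-4-one
Conditions: BnBr, K2CO3, Bu4NI (cat.), DMF, 70 °C
Reagents that add atoms: benzyl bromide BrCc1ccccc1
Why: Williamson etherification of the chelated 5-hydroxyl, the only acidic site, needs heat in DMF but removes the proton that would quench the base of step 4 and gives an ether that falls in the final hydrogenolysis.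

Step 4
Reactants: 5 5-(benzyloxy)-7-methoxy-2-(4-methoxyphenyl)-4H-chromen-4-one
Product: 7 5-(benzyloxy)-3-iodo-7-methoxy-2-(4-methoxyphenyl)-4H-chromen-4-one, via 3-lithioflavone 6 (not isolated)
Conditions: LiN(i-Pr)2, THF, −78 °C; then I2, −78 °C to rt
Reagents that add atoms: iodine II
Why: Deprotonation–iodination: C3–H is the most acidic C–H of a 2-arylchromone (vinylic, next to the lithium-chelating carbonyl), so lithiation at −78 °C and an I2 quench should place iodine at C3 and not on the electron-rich ring A, where electrophilic iodination would go.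

Step 5
Reactants: 8 3,5-bis(benzyloxy)phenol
Product: 9 [3,5-bis(benzyloxy)phenoxy]tri(propan-2-yl)silane
Conditions: i-Pr3SiCl, imidazole, DMF, rt
Reagents that add atoms: chlorotri(propan-2-yl)silane CC(C)[Si](Cl)(C(C)C)C(C)C
Why: Imidazole-promoted silylation of the only hydroxyl gives a bulky silyl ether that is inert to n-BuLi, does not direct metalation and is later removed by fluoride beside benzyl ethers (silyl ether protection).

Step 6
Reactants: 9 [3,5-bis(benzyloxy)phenoxy]tri(propan-2-yl)silane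
Product: 11 2-[2,6-bis(benzyloxy)-4-(triisopropylsilyloxy)phenyl]-4,4,5,5-tetramethyl-1,3,2-dioxaborolane, via aryllithium 10 (not isolated)
Conditions: n-BuLi, THF, 0 °C; then i-PrOB(pin), −78 °C to rt; aq. NH4Cl
Reagents that add atoms: 2-isopropoxy-4,4,5,5-tetramethyl-1,3,2-dioxaborolane CC(C)OB1OC(C)(C)C(C)(C)O1
Why: Directed ortho-metalation: the ring C–H flanked by both benzyloxy groups is the most acidic and is held by two coordinating oxygens, the silyloxy side is shielded, and the aryllithium is trapped by the isopropoxy pinacol borate, while working at 0 °C or below keeps benzylic deprotonation and [1,2]-Wittig rearrangement out.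

Step 7
Reactants: 7 5-(benzyloxy)-3-iodo-7-methoxy-2-(4-methoxyphenyl)-4H-chromen-4-one; 11 2-[2,6-bis(benzyloxy)-4-(triisopropylsilyloxy)phenyl]-4,4,5,5-tetramethyl-1,3,2-dioxaborolane
Product: 12 5-(benzyloxy)-3-[2,6-bis(benzyloxy)-4-(triisopropylsilyloxy)phenyl]-7-methoxy-2-(4-methoxyphenyl)-4H-chromen-4-one
Conditions: Pd(OAc)2 (5 mol %), SPhos (10 mol %), K3PO4, toluene/H2O (10:1), 100 °C; 11 in excess
Reagents that add atoms: none
Why: Suzuki–Miyaura coupling of an alpha-iodoenone, which adds readily to zerovalent palladium, with a doubly ortho-substituted aryl boronate; the dialkylbiarylphosphine SPhos is the established ligand for tetra-ortho-substituted biaryls, and excess 11 offsets protodeboronation.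

Step 8
Reactants: 12 5-(benzyloxy)-3-[2,6-bis(benzyloxy)-4-(triisopropylsilyloxy)phenyl]-7-methoxy-2-(4-methoxyphenyl)-4H-chromen-4-one
Product: 13 5-(benzyloxy)-3-[2,6-bis(benzyloxy)-4-hydroxyphenyl]-7-methoxy-2-(4-methoxyphenyl)-4H-chromen-4-one
Conditions: Bu4NF, THF, 0 °C; aq. NH4Cl
Reagents that add atoms: none
Why: Fluoride cleaves the aryl silyl ether (desilylation driven by the Si–F bond) and leaves the benzyl ethers and the chromone alone, freeing the one phenol that becomes O1''.

Step 9
Reactants: 13 5-(benzyloxy)-3-[2,6-bis(benzyloxy)-4-hydroxyphenyl]-7-methoxy-2-(4-methoxyphenyl)-4H-chromen-4-one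
Product: 14 5-(benzyloxy)-3-[2,6-bis(benzyloxy)-3-formyl-4-hydroxyphenyl]-7-methoxy-2-(4-methoxyphenyl)-4H-chromen-4-one
Conditions: MgCl2, Et3N, (CH2O)n, MeCN, reflux; aq. HCl
Reagents that add atoms: paraformaldehyde (as formaldehyde) C=O
Why: Casnati–Skattebøl ortho-formylation: the magnesium phenoxide delivers formaldehyde only ortho to the free phenol, the two ortho positions of 13 are equivalent, and the aryl ethers of flavone ring A cannot take part, so a single salicylaldehyde should result.

Step 10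
Reactants: 14 5-(benzyloxy)-3-[2,6-bis(benzyloxy)-3-formyl-4-hydroxyphenyl]-7-methoxy-2-(4-methoxyphenyl)-4H-chromen-4-one
Product: 15 5-(benzyloxy)-3-[2,6-bis(benzyloxy)-4-hydroxy-3-(hydroxymethyl)phenyl]-7-methoxy-2-(4-methoxyphenyl)-4H-chromen-4-one
Conditions: NaBH4, THF/MeOH, 0 °C; neutral work-up, used without chromatography on acidic silica
Reagents that add atoms: none
Why: Hydride reduction of the aldehyde by NaBH4, which leaves the vinylogous ester carbonyl of the flavone alone at 0 °C, gives the ortho-hydroxybenzyl alcohol, which is kept away from acid until step 11.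

Step 11
Reactants: 15 5-(benzyloxy)-3-[2,6-bis(benzyloxy)-4-hydroxy-3-(hydroxymethyl)phenyl]-7-methoxy-2-(4-methoxyphenyl)-4H-chromen-4-one; 16 4-vinylphenol
Product: 19 3-[(2R)-5,7-bis(benzyloxy)-2-(4-hydroxyphenyl)-3,4-dihydro-2H-chromen-6-yl]-5-(benzyloxy)-7-methoxy-2-(4-methoxyphenyl)-4H-chromen-4-one, via ortho-quinone methide 17 (not isolated), via para-quinone methide adduct 18 (not isolated)
Conditions: (R)-TRIP [(R)-3,3'-bis(2,4,6-triisopropylphenyl)-1,1'-binaphthyl-2,2'-diyl hydrogen phosphate] (10 mol %), 16 (3 equiv), toluene/CH2Cl2, −20 °C, slow addition of 15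
Reagents that add atoms: none
Why: Proposed new method: the phosphoric acid ionises the benzylic alcohol of 15, whose cation is stabilised by O5'', O7'' and O1'', to ortho-quinone methide 17; the CH2 terminus of 4-vinylphenol adds to the unsubstituted methide carbon (C3''–C4''), the charge arriving at C2'' is absorbed by the para-hydroxyl as para-quinone methide 18, and the ring A'' phenol then closes ring C'' on C2'' (O1''–C2''), a formal [4+2] (stepwise oxa-Diels–Alder) annulation. The closest known reaction types are chiral phosphoric acid-catalysed [4+2] cyclisations of in situ ortho-quinone methides with hydroxystyrenes and phosphoric acid-catalysed asymmetric 1,6-additions to para-quinone methides, but neither has been shown for a methide carbon without a substituent or for a 4-hydroxystyrene as the two-carbon partner. Ring C'' closes in a 6-exo-trig oxa-1,6-addition. C2'', the only new stereocentre, is set in that closure by the chiral phosphate, which is expected to bridge the ring A'' hydroxyl (P=O acceptor) and the quinone methide oxygen that was the 4-hydroxyl (P–OH donor) and so to expose one face of C2''; the (R)-acid is taken to give 2R. The step needs regioselectivity for the 2-aryl 6-linked flavan and chemoselectivity for cross-coupling over self-condensation: the benzyl ethers on O5'' and O7'' leave O1'' as the only oxygen able to form the quinone methide or close the ring, the polarity of the styrene puts its aryl-bearing carbon on oxygen, and excess 16 with slow addition of 15 at low temperature should hold back oligomerisation of 17 and acid-mediated reopening of 19.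

Step 12
Reactants: 19 3-[(2R)-5,7-bis(benzyloxy)-2-(4-hydroxyphenyl)-3,4-dihydro-2H-chromen-6-yl]-5-(benzyloxy)-7-methoxy-2-(4-methoxyphenyl)-4H-chromen-4-one
Product: 20 3-[(2R)-5,7-bis(benzyloxy)-2-[4-(benzyloxy)phenyl]-3,4-dihydro-2H-chromen-6-yl]-5-(benzyloxy)-7-methoxy-2-(4-methoxyphenyl)-4H-chromen-4-one
Conditions: BnBr, K2CO3, DMF, rt
Reagents that add atoms: benzyl bromide BrCc1ccccc1
Why: Williamson etherification of the only phenol is needed because a free para-hydroxyl would let DDQ turn C2'' into a para-quinone methide in step 13.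

Step 13
Reactants: 20 3-[(2R)-5,7-bis(benzyloxy)-2-[4-(benzyloxy)phenyl]-3,4-dihydro-2H-chromen-6-yl]-5-(benzyloxy)-7-methoxy-2-(4-methoxyphenyl)-4H-chromen-4-one
Product: 21 3-[(2R)-5,7-bis(benzyloxy)-2-[4-(benzyloxy)phenyl]-4-hydroxy-3,4-dihydro-2H-chromen-6-yl]-5-(benzyloxy)-7-methoxy-2-(4-methoxyphenyl)-4H-chromen-4-one (both C4'' epimers)
Conditions: DDQ (1.2 equiv), CH2Cl2/H2O (10:1), 0 °C to rt
Reagents that add atoms: water O
Why: Benzylic oxidation by hydride abstraction: DDQ removes hydride from C4'', whose cation is stabilised by O5'', O7'' and O1'' as in the known C4 functionalisation of 5,7-dialkoxyflavans, and water traps the cation as the flavan-4-ol (either epimer serves) without touching C2''.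

Step 14
Reactants: 21 3-[(2R)-5,7-bis(benzyloxy)-2-[4-(benzyloxy)phenyl]-4-hydroxy-3,4-dihydro-2H-chromen-6-yl]-5-(benzyloxy)-7-methoxy-2-(4-methoxyphenyl)-4H-chromen-4-one
Product: 22 3-[(2R)-5,7-bis(benzyloxy)-2-[4-(benzyloxy)phenyl]-4-oxo-3,4-dihydro-2H-chromen-6-yl]-5-(benzyloxy)-7-methoxy-2-(4-methoxyphenyl)-4H-chromen-4-one
Conditions: Dess–Martin periodinane, pyridine, CH2Cl2, 0 °C to rt
Reagents that add atoms: none
Why: Dess–Martin oxidation of the secondary benzylic alcohol to the aryl ketone runs under buffered, non-basic conditions that cannot open ring C'' by a retro-oxa-Michael reaction, so C2'' keeps its configuration.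

Step 15
Reactants: 22 3-[(2R)-5,7-bis(benzyloxy)-2-[4-(benzyloxy)phenyl]-4-oxo-3,4-dihydro-2H-chromen-6-yl]-5-(benzyloxy)-7-methoxy-2-(4-methoxyphenyl)-4H-chromen-4-one
Product: 23 3-[(2R)-5,7-dihydroxy-2-(4-hydroxyphenyl)-4-oxo-3,4-dihydro-2H-chromen-6-yl]-5-hydroxy-7-methoxy-2-(4-methoxyphenyl)-4H-chromen-4-one (CNP0292254.1)
Conditions: H2 (1 atm), 10% Pd/C, EtOAc/MeOH, rt; stopped at full debenzylation
Reagents that add atoms: none
Why: Hydrogenolysis of the four benzyl ethers over Pd/C is neutral, so the flavanone should not racemise, and the tetrasubstituted flavone double bond, both ketones and the cyclic C2''–O1'' ether are expected to persist at room temperature and 1 atm.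

**Compound list**
1 | 1-(2,6-dihydroxy-4-methoxyphenyl)ethanone | CC(=O)c1c(O)cc(OC)cc1O | starting material
2 | 4-methoxybenzoyl chloride | COc1ccc(C(=O)Cl)cc1 | starting material
3 | 1-(2,6-dihydroxy-4-methoxyphenyl)-3-(4-methoxyphenyl)propane-1,3-dione | COc1ccc(cc1)C(=O)CC(=O)c1c(O)cc(OC)cc1O | intermediate
4 | 5-hydroxy-7-methoxy-2-(4-methoxyphenyl)-4H-chromen-4-one | COc1ccc(cc1)-c1cc(=O)c2c(O)cc(OC)cc2o1 | intermediate
5 | 5-(benzyloxy)-7-methoxy-2-(4-methoxyphenyl)-4H-chromen-4-one | COc1ccc(cc1)-c1cc(=O)c2c(OCc3ccccc3)cc(OC)cc2o1 | intermediate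
6 | 5-(benzyloxy)-3-lithio-7-methoxy-2-(4-methoxyphenyl)-4H-chromen-4-one | [Li]c1c(-c2ccc(OC)cc2)oc2cc(OC)cc(OCc3ccccc3)c2c1=O | intermediate (not isolated)
7 | 5-(benzyloxy)-3-iodo-7-methoxy-2-(4-methoxyphenyl)-4H-chromen-4-one | COc1ccc(cc1)-c1oc2cc(OC)cc(OCc3ccccc3)c2c(=O)c1I | intermediate
8 | 3,5-bis(benzyloxy)phenol | Oc1cc(OCc2ccccc2)cc(OCc2ccccc2)c1 | starting material
9 | [3,5-bis(benzyloxy)phenoxy]tri(propan-2-yl)silane | CC(C)[Si](Oc1cc(OCc2ccccc2)cc(OCc2ccccc2)c1)(C(C)C)C(C)C | intermediate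
10 | [2,6-bis(benzyloxy)-4-(triisopropylsilyloxy)phenyl]lithium | [Li]c1c(OCc2ccccc2)cc(O[Si](C(C)C)(C(C)C)C(C)C)cc1OCc1ccccc1 | intermediate (not isolated)
11 | 2-[2,6-bis(benzyloxy)-4-(triisopropylsilyloxy)phenyl]-4,4,5,5-tetramethyl-1,3,2-dioxaborolane | CC(C)[Si](Oc1cc(OCc2ccccc2)c(B2OC(C)(C)C(C)(C)O2)c(OCc2ccccc2)c1)(C(C)C)C(C)C | intermediate
12 | 5-(benzyloxy)-3-[2,6-bis(benzyloxy)-4-(triisopropylsilyloxy)phenyl]-7-methoxy-2-(4-methoxyphenyl)-4H-chromen-4-one | COc1ccc(cc1)-c1oc2cc(OC)cc(OCc3ccccc3)c2c(=O)c1-c1c(OCc2ccccc2)cc(O[Si](C(C)C)(C(C)C)C(C)C)cc1OCc1ccccc1 | intermediate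
13 | 5-(benzyloxy)-3-[2,6-bis(benzyloxy)-4-hydroxyphenyl]-7-methoxy-2-(4-methoxyphenyl)-4H-chromen-4-one | COc1ccc(cc1)-c1oc2cc(OC)cc(OCc3ccccc3)c2c(=O)c1-c1c(OCc2ccccc2)cc(O)cc1OCc1ccccc1 | intermediate
14 | 5-(benzyloxy)-3-[2,6-bis(benzyloxy)-3-formyl-4-hydroxyphenyl]-7-methoxy-2-(4-methoxyphenyl)-4H-chromen-4-one | COc1ccc(cc1)-c1oc2cc(OC)cc(OCc3ccccc3)c2c(=O)c1-c1c(OCc2ccccc2)cc(O)c(C=O)c1OCc1ccccc1 | intermediate
15 | 5-(benzyloxy)-3-[2,6-bis(benzyloxy)-4-hydroxy-3-(hydroxymethyl)phenyl]-7-methoxy-2-(4-methoxyphenyl)-4H-chromen-4-one | COc1ccc(cc1)-c1oc2cc(OC)cc(OCc3ccccc3)c2c(=O)c1-c1c(OCc2ccccc2)cc(O)c(CO)c1OCc1ccccc1 | intermediate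
16 | 4-vinylphenol | C=Cc1ccc(O)cc1 | starting material
17 | ortho-quinone methide of 15 (C8a''=O, exocyclic C4''H2) | C=C1C(=O)C=C(OCc2ccccc2)C(=C1OCc1ccccc1)c1c(-c2ccc(OC)cc2)oc2cc(OC)cc(OCc3ccccc3)c2c1=O | intermediate (not isolated)
18 | para-quinone methide adduct (ring A'' phenol–CH2CH2–CH= cyclohexadienone) | O=C1C=CC(=CCCc2c(O)cc(OCc3ccccc3)c(c2OCc2ccccc2)-c2c(-c3ccc(OC)cc3)oc3cc(OC)cc(OCc4ccccc4)c3c2=O)C=C1 | intermediate (not isolated)
19 | 3-[(2R)-5,7-bis(benzyloxy)-2-(4-hydroxyphenyl)-3,4-dihydro-2H-chromen-6-yl]-5-(benzyloxy)-7-methoxy-2-(4-methoxyphenyl)-4H-chromen-4-one | COc1ccc(-c2oc3cc(OC)cc(OCc4ccccc4)c3c(=O)c2-c2c(OCc4ccccc4)cc3c(c2OCc2ccccc2)CC[C@H](c2ccc(O)cc2)O3)cc1 | intermediate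
20 | 3-[(2R)-5,7-bis(benzyloxy)-2-[4-(benzyloxy)phenyl]-3,4-dihydro-2H-chromen-6-yl]-5-(benzyloxy)-7-methoxy-2-(4-methoxyphenyl)-4H-chromen-4-one | COc1ccc(-c2oc3cc(OC)cc(OCc4ccccc4)c3c(=O)c2-c2c(OCc4ccccc4)cc3c(c2OCc2ccccc2)CC[C@H](c2ccc(OCc4ccccc4)cc2)O3)cc1 | intermediate
21 | 3-[(2R)-5,7-bis(benzyloxy)-2-[4-(benzyloxy)phenyl]-4-hydroxy-3,4-dihydro-2H-chromen-6-yl]-5-(benzyloxy)-7-methoxy-2-(4-methoxyphenyl)-4H-chromen-4-one (C4'' epimers) | COc1ccc(-c2oc3cc(OC)cc(OCc4ccccc4)c3c(=O)c2-c2c(OCc4ccccc4)cc3c(c2OCc2ccccc2)C(O)C[C@H](c2ccc(OCc4ccccc4)cc2)O3)cc1 | intermediate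
22 | 3-[(2R)-5,7-bis(benzyloxy)-2-[4-(benzyloxy)phenyl]-4-oxo-3,4-dihydro-2H-chromen-6-yl]-5-(benzyloxy)-7-methoxy-2-(4-methoxyphenyl)-4H-chromen-4-one | COc1ccc(-c2oc3cc(OC)cc(OCc4ccccc4)c3c(=O)c2-c2c(OCc4ccccc4)cc3c(c2OCc2ccccc2)C(=O)C[C@H](c2ccc(OCc4ccccc4)cc2)O3)cc1 | intermediate
23 | 3-[(2R)-5,7-dihydroxy-2-(4-hydroxyphenyl)-4-oxo-3,4-dihydro-2H-chromen-6-yl]-5-hydroxy-7-methoxy-2-(4-methoxyphenyl)-4H-chromen-4-one | COc1ccc(-c2oc3cc(OC)cc(O)c3c(=O)c2-c2c(O)cc3c(c2O)C(=O)C[C@H](c2ccc(O)cc2)O3)cc1 | target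

**Totals**
Total step count: 15.
Longest linear sequence: 13 steps (steps 1–4 and 7–15, from compound 1).

**Steps most likely to fail**

Step 11 (proposed new method). Three processes threaten it:
- The quinone methide can self-condense through the free C8'' position of another molecule, and 4-vinylphenol can oligomerise cationically.
- Facial selectivity in the ring closure may be poor, because the phosphate must span two remote hydrogen-bond sites.
- Acid-reversible opening of ring C'' can erode the enantiomeric purity.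

Fallback (known chemistry), setting out from aldehyde 14 and returning at benzyl ether 20: Claisen–Schmidt condensation of 14 with commercial 4'-(benzyloxy)acetophenone (KOH, EtOH) should give the (E)-enone F1. Hydrogenation of the alkene alone over RhCl(PPh3)3 gives the saturated ketone F2. Corey–Bakshi–Shibata reduction with the (R)-2-methyl-oxazaborolidine and BH3·SMe2 gives the (S)-carbinol F3. Mitsunobu cyclisation (PPh3, DIAD, THF, 0 °C) then lets the ring A'' phenol displace the activated benzylic hydroxyl with inversion, forming O1''–C2'' and the (2R)-flavan 20, which re-enters at step 13.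

Step 7. Transmetalation at the doubly ortho-alkoxylated boronate may be slow, letting protodeboronation and reductive deiodination overtake the coupling.

Fallback, setting out from silyl ether 9 and returning at biaryl 12: aryllithium 10, generated as in step 6, is transmetalated with ZnCl2 to the arylzinc chloride F4. This is coupled with iodide 7 in a Negishi reaction (Pd(OAc)2, SPhos, THF, 60 °C), which removes the boron species and the aqueous base.

Step 13. Hydride abstraction may occur at C2'' instead of C4'', which would open ring C'' and scramble the stereocentre. The C4'' cation may also lose a proton to a flav-3-ene that is oxidised further, and the benzyl ethers may be oxidised slowly.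

Fallback, setting out from flavan 20 and returning at flavan-4-ol 21: benzylic acetoxylation with Pb(OAc)4 in benzene at rt, known for 5,7-dialkoxyflavans, should give the 4''-acetate F5. Methanolysis (K2CO3, MeOH, 0 °C) then gives 21.

**Further compounds**
F1 | step 11 | (E)-3-{2,4-bis(benzyloxy)-3-[5-(benzyloxy)-7-methoxy-2-(4-methoxyphenyl)-4-oxo-4H-chromen-3-yl]-6-hydroxyphenyl}-1-[4-(benzyloxy)phenyl]prop-2-en-1-one | O=C(/C=C/c1c(O)cc(OCc2ccccc2)c(c1OCc1ccccc1)-c1c(-c2ccc(OC)cc2)oc2cc(OC)cc(OCc3ccccc3)c2c1=O)c1ccc(OCc2ccccc2)cc1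
F2 | step 11 | 3-{2,4-bis(benzyloxy)-3-[5-(benzyloxy)-7-methoxy-2-(4-methoxyphenyl)-4-oxo-4H-chromen-3-yl]-6-hydroxyphenyl}-1-[4-(benzyloxy)phenyl]propan-1-one | O=C(CCc1c(O)cc(OCc2ccccc2)c(c1OCc1ccccc1)-c1c(-c2ccc(OC)cc2)oc2cc(OC)cc(OCc3ccccc3)c2c1=O)c1ccc(OCc2ccccc2)cc1
F3 | step 11 | 5-(benzyloxy)-3-{2,6-bis(benzyloxy)-3-[(3S)-3-[4-(benzyloxy)phenyl]-3-hydroxypropyl]-4-hydroxyphenyl}-7-methoxy-2-(4-methoxyphenyl)-4H-chromen-4-one | O[C@@H](CCc1c(O)cc(OCc2ccccc2)c(c1OCc1ccccc1)-c1c(-c2ccc(OC)cc2)oc2cc(OC)cc(OCc3ccccc3)c2c1=O)c1ccc(OCc2ccccc2)cc1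
F4 | step 7 | [2,6-bis(benzyloxy)-4-(triisopropylsilyloxy)phenyl]zinc chloride | Cl[Zn]c1c(OCc2ccccc2)cc(O[Si](C(C)C)(C(C)C)C(C)C)cc1OCc1ccccc1
F5 | step 13 | (2R)-5,7-bis(benzyloxy)-2-[4-(benzyloxy)phenyl]-6-[5-(benzyloxy)-7-methoxy-2-(4-methoxyphenyl)-4-oxo-4H-chromen-3-yl]-3,4-dihydro-2H-chromen-4-yl acetate (C4'' epimers) | COc1ccc(-c2oc3cc(OC)cc(OCc4ccccc4)c3c(=O)c2-c2c(OCc4ccccc4)cc3c(c2OCc2ccccc2)C(OC(C)=O)C[C@H](c2ccc(OCc4ccccc4)cc2)O3)cc1
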